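The dihydropyranone ring is cut at C4–C5 and O1–C6. Its vinylogous ester O1–C6(CH3)=C5–C4=O is read as propyne (C5, C6, CH3) trapped between the acyl carbon C4 and the hydroxyl oxygen O1 of an (R)-3-hydroxyacyl unit O1–C2–C3–C4. In one flask, 1-propynyllithium attacks the amide carbonyl C4 of an (R)-β-hydroxy morpholine amide, the morpholine that is expelled adds to the new ynone as a relay, and acid closes O1–C6 with loss of the amine. The amide is reached in two steps from oleyl bromide, (R)-epichlorohydrin and CO; C2 comes from the chiral pool.

Key step: step 3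

Remark: ring numbering is O1, C2 (stereocentre, R by CIP), C3, C4 (C=O), C5, C6 (C–CH3); oleyl bromide and 1-propynyllithium are taken as catalogue compounds.

Step 1
Reactants: 1 (Z)-1-bromooctadec-9-ene (oleyl bromide); 2 (R)-2-(chloromethyl)oxirane [(R)-epichlorohydrin]
Product: 5 (R)-2-[(Z)-nonadec-10-en-1-yl]oxirane, via oleylmagnesium bromide 3 (not isolated), via chlorohydrin 4 (not isolated)
Conditions: Mg, THF, 45 °C; then 2, CuI (10 mol%), THF, −40 to 0 °C; then 5 M aq. NaOH, rt
Reagents that add atoms: none
Why: Copper-catalysed Grignard opening of the epoxide of 2 at its unsubstituted ring carbon outruns substitution at the C–Cl carbon, so the stereocentre is never a reaction site, and hydroxide then closes chlorohydrin 4 by intramolecular Williamson displacement of chloride, which transposes the oxirane and keeps the R descriptor; the Z-alkene is a spectator.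

Step 2
Reactants: 5 (R)-2-[(Z)-nonadec-10-en-1-yl]oxirane
Product: 7 (R,Z)-3-hydroxy-1-(morpholin-4-yl)docos-13-en-1-one, via silyl ether 6 (not isolated)
Conditions: Co2(CO)8 (5 mol%), 4-(trimethylsilyl)morpholine (1.3 equiv), CO (1 atm), EtOAc, rt; then MeOH, citric acid, rt
Reagents that add atoms: carbon monoxide, [C-]#[O+]; 4-(trimethylsilyl)morpholine, C[Si](C)(C)N1CCOCC1
Why: Cobalt-catalysed carbonylative ring opening of a terminal epoxide with a silyl amine: Co(CO)4− opens the silyl-activated oxirane at the terminal CH2 (C2 untouched, configuration retained), CO inserts into the alkyl–cobalt bond and the acylcobalt is aminolysed by the silyl amine to silyl ether 6, which methanolic acid desilylates.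

Step 3
Reactants: 7 (R,Z)-3-hydroxy-1-(morpholin-4-yl)docos-13-en-1-one; 8 1-propynyllithium
Product: 12 (R)-6-methyl-2-[(Z)-nonadec-10-en-1-yl]-2,3-dihydro-4H-pyran-4-one, via dilithio tetrahedral adduct 9 (not isolated), via hydroxy ynone 10 (not isolated), via morpholino enone 11 (not isolated)
Conditions: 8 (3 equiv), THF, −78 to 0 °C; then MeOH, rt; then 2 M aq. HCl, rt
Reagents that add atoms: none
Why: One equivalent of 8 deprotonates the hydroxyl and a second adds to the amide carbonyl to give the chelated adduct 9, which does not collapse in THF, so a single propynyl group is transferred (C4–C5); methanol then releases ynone 10 together with morpholine, which adds to C6 to give the vinylogous amide 11, and aqueous HCl O-protonates 11 so that the C2 hydroxyl attacks C6 and morpholinium is expelled (O1–C6). The closest known chemistry is ketone synthesis from morpholine amides joined to the enaminone addition–elimination cyclisation used for chromones and for 2-alkyl-6-methyl-dihydropyranones from β-hydroxy ynones. The six-membered ring closes 6-exo-trig on the iminium carbon C6, which is formally the 6-endo-dig hydroalkoxylation of the ynone. No stereocentre is created: C2 (R) is carried from 2 and its C–O bond is never broken, while E/Z isomers of 11 and any methanol adduct or β-diketone from hydrolysis converge on the same ring. The step needs mono-addition, six- over five-membered closure and no dehydration or retro-aldol cleavage; these are secured by the stable adduct 9, by the relay amine sitting on C6 as the only leaving group, and by fast conversion of the electrophilic ynone into the unreactive vinylogous amide. Dilute acid at room temperature for a short time should avoid retro-oxa-Michael opening at C2.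

Compound list
1 | (Z)-1-bromooctadec-9-ene (oleyl bromide) | CCCCCCCC/C=C\CCCCCCCCBr | starting material
2 | (R)-2-(chloromethyl)oxirane [(R)-epichlorohydrin] | ClC[C@H]1CO1 | starting material
3 | (Z)-octadec-9-en-1-ylmagnesium bromide (oleylmagnesium bromide) | CCCCCCCC/C=C\CCCCCCCC[Mg]Br | intermediate
4 | (R,Z)-1-chlorohenicos-12-en-2-ol | CCCCCCCC/C=C\CCCCCCCCC[C@@H](O)CCl | intermediate
5 | (R)-2-[(Z)-nonadec-10-en-1-yl]oxirane | CCCCCCCC/C=C\CCCCCCCCC[C@@H]1CO1 | intermediate
6 | (R,Z)-1-(morpholin-4-yl)-3-(trimethylsilyloxy)docos-13-en-1-one | CCCCCCCC/C=C\CCCCCCCCC[C@@H](O[Si](C)(C)C)CC(=O)N1CCOCC1 | intermediate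
7 | (R,Z)-3-hydroxy-1-(morpholin-4-yl)docos-13-en-1-one | CCCCCCCC/C=C\CCCCCCCCC[C@@H](O)CC(=O)N1CCOCC1 | intermediate
8 | 1-propynyllithium | [Li]C#CC | starting material
9 | dilithium salt of the tetrahedral adduct, (6R,16Z)-4-(morpholin-4-yl)pentacos-16-en-2-yne-4,6-diol dilithium dialkoxide (epimers at C4) | CCCCCCCC/C=C\CCCCCCCCC[C@@H](O[Li])CC(O[Li])(C#CC)N1CCOCC1 | intermediate
10 | (R,Z)-6-hydroxypentacos-16-en-2-yn-4-one | CCCCCCCC/C=C\CCCCCCCCC[C@@H](O)CC(=O)C#CC | intermediate
11 | (2E,6R,16Z)-6-hydroxy-2-(morpholin-4-yl)pentacosa-2,16-dien-4-one | CCCCCCCC/C=C\CCCCCCCCC[C@@H](O)CC(=O)/C=C(\C)N1CCOCC1 | intermediate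
12 | (R)-6-methyl-2-[(Z)-nonadec-10-en-1-yl]-2,3-dihydro-4H-pyran-4-one | CCCCCCCC/C=C\CCCCCCCCC[C@@H]1CC(=O)C=C(C)O1 | target

Total step count: 3
Longest linear sequence: 3 steps (1 → 5 → 7 → 12)

Steps most likely to fail

Step 3. The methoxide present after the methanol quench may dehydrate (E1cB) or retro-aldolise the β-hydroxy ynone faster than the amine adds. The acid stage may also reopen the ring by retro-oxa-Michael reaction and erode the configuration at C2. The fallback sets out from 7 and comes back at 12. Silylation of 7 (TESCl, imidazole, CH2Cl2) gives (R,Z)-1-(morpholin-4-yl)-3-(triethylsilyloxy)docos-13-en-1-one F1. 1-Propynylmagnesium bromide in THF at 0 °C, quenched into cold aqueous citric acid so that morpholine stays as its salt, gives the isolated (R,Z)-6-(triethylsilyloxy)pentacos-16-en-2-yn-4-one F2, in which no alkoxide and no free amine meet the ynone. TsOH·H2O in MeOH at 0 °C removes the silyl group to give 10, this time isolated. Ph3PAuNTf2 (5 mol%) in CH2Cl2 then closes 10 by 6-endo-dig hydroalkoxylation under neutral conditions to 12.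

Step 2. Carbonyl insertion at 1 atm may be slow enough for direct aminolysis of the epoxide by the silyl amine to compete. Cobalt hydride formed from adventitious moisture may also migrate or isomerise the Z-alkene. The fallback sets out from 5 and comes back at 7, separating carbonylation from amide formation. Ring-expanding carbonylation of 5 with the ion-pair catalyst [(salph)Al(THF)2][Co(CO)4] under CO pressure in THF inserts CO into the CH2–O bond and should give (R)-4-[(Z)-nonadec-10-en-1-yl]oxetan-2-one F3 with the stereocentre retained. Morpholine pre-complexed with AlMe3 in CH2Cl2 then opens F3 at the acyl carbon to return 7.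

Step 1. Wurtz-type homocoupling may consume the bromide during Grignard formation. Direct substitution at the C–Cl carbon of 2 may compete with epoxide opening, which would deliver the enantiomeric oxirane and lower the enantiomeric purity. Ring closure may stall in the magnesium hydroxide slurry. The fallback sets out from 1, avoids epichlorohydrin and the epoxide altogether, and comes back at 7. The dianion of ethyl acetoacetate (NaH, then n-BuLi, THF, 0 °C) is alkylated at its terminal carbon by 1 to give ethyl (Z)-3-oxodocos-13-enoate F4. Asymmetric hydrogenation of the keto group with RuCl2[(R)-BINAP] (H2, EtOH), a catalyst that should spare the isolated disubstituted alkene, gives ethyl (R,Z)-3-hydroxydocos-13-enoate F5. Aminolysis with morpholine/AlMe3 in toluene returns 7.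

Further compounds
F1 | step 3 | (R,Z)-1-(morpholin-4-yl)-3-(triethylsilyloxy)docos-13-en-1-one | CCCCCCCC/C=C\CCCCCCCCC[C@@H](O[Si](CC)(CC)CC)CC(=O)N1CCOCC1
F2 | step 3 | (R,Z)-6-(triethylsilyloxy)pentacos-16-en-2-yn-4-one | CCCCCCCC/C=C\CCCCCCCCC[C@@H](O[Si](CC)(CC)CC)CC(=O)C#CC
F3 | step 2 | (R)-4-[(Z)-nonadec-10-en-1-yl]oxetan-2-one | CCCCCCCC/C=C\CCCCCCCCC[C@@H]1CC(=O)O1
F4 | step 1 | ethyl (Z)-3-oxodocos-13-enoate | CCCCCCCC/C=C\CCCCCCCCCC(=O)CC(=O)OCC
F5 | step 1 | ethyl (R,Z)-3-hydroxydocos-13-enoate | CCCCCCCC/C=C\CCCCCCCCC[C@@H](O)CC(=O)OCC
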